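Epsilon's sites need 28.0 mM of incoming ligand, less than the 40 mM charged, while zeta's need 400 mM against the same charge, and at 60.0 min the complex with four exchanged reads 56.0% in epsilon and 0.2% in zeta.

| flask | starting complex | incoming ligand | remark | time |
|---|---|---|---|---|
| epsilon | 7 mM | 40 mM (in portions, 2) | run made earlier; portions every 3.0 min |  |
| zeta | 100 mM | 40 mM (in portions, 2) | run made earlier; portions every 3.0 min |  |
| birch | 5.0 mM | 40.0 mM (in portions, 2) | the portions of incoming ligand follow each other after 3.0 min, the first at the start | 1.5 h |
| ash | 10 mM | 40.0 mM (in portions, 2) | the portions of incoming ligand follow each other after 3.0 min, the first at the start | 1.5 h |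
| elm | 20 mM | 40.0 mM (in portions, 2) | the portions of incoming ligand follow each other after 3.0 min, the first at the start | 1.5 h |
| oak | 40 mM | 40.0 mM (in portions, 2) | the portions of incoming ligand follow each other after 3.0 min, the first at the start | 1.5 h |
| cedar | 80 mM | 40.0 mM (in portions, 2) | the portions of incoming ligand follow each other after 3.0 min, the first at the start | 1.5 h |

| run | time / min | complex with four exchanged / % |
|---|---|---|
| epsilon | 10.0 | 5.8 |
| epsilon | 20.0 | 18.8 |
| epsilon | 30.0 | 29.7 |
| epsilon | 40.0 | 40.7 |
| epsilon | 50.0 | 46.4 |
| epsilon | 60.0 | 56.0 |
| zeta | 10.0 | 1.5 |
| zeta | 20.0 | 0 |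
| zeta | 30.0 | 0.3 |
| zeta | 40.0 | 1.4 |
| zeta | 50.0 | 0.5 |
| zeta | 60.0 | 0.2 |

(scatter of a reading: 1 percentage point)

- percentages count the starting complex that a species holds: one homo dimer counts as two
- steps that have been proposed: complex with three exchanged + incoming ligand -> leaving ligand + complex with four exchanged; complex with one exchanged + incoming ligand -> leaving ligand + complex with two exchanged; starting complex + incoming ligand -> leaving ligand + complex with one exchanged; 2 starting complex -> homo dimer; complex with two exchanged + incoming ligand -> leaving ligand + complex with three exchanged
- "hardly changes" means that all values lie within two and a half points (for a concentration: within two and a half percent of the largest)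

1. [complex with four exchanged] at the end for birch, ash, elm, oak, cedar, in this order
2. how that number moves from the first to the last of them (hardly changes / falls, then rises / rises all the way / falls all the way / rises, then falls)

So we first ask who runs out, and for elm we reckon 0.500 as the fill, the incoming ligand charged divided by 4 times the starting complex charged. Where the fill exceeds one, the starting complex is the limiting reagent and caps the product; below one the cap is a quarter of the incoming ligand, 10.0 mM. Birch, at fill 2.00, is therefore capped at 5.0 mM, and ash, at fill 1.00, at 10.0 mM.

The next question is how much reaches the end below one. If incoming ligand lands evenly on the sites, the share with 4 taken is the fill to the power 4, a small correction on a flask of partly exchanged complexes. Zeta, at fill 0.100, would hold 0.0100%, and its readings of 1.5% or less, with scatter 1 percentage point, do not contradict this. Our row then ends with 1.25 mM for elm, 0.156 mM for oak and 0.0195 mM for cedar, so, going by the caps on birch and ash, we expect a rise to ash and then a fall.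

The forecast gives 4.3 mM, 6 mM, 3 mM, 0.7 mM and 0.1 mM, shape rises, then falls, holding that “ligand is exhausted with a statistical spread”; its elm figure lies above ours.

The flasks give 4.03 mM, 4.38 mM, 0.230 mM, 0.0235 mM and 0.00356 mM, shape rises, then falls.

    complex with three exchanged + incoming ligand → leaving ligand + complex with four exchanged (k = 0.0150 L mol⁻¹ s⁻¹)
    complex with one exchanged + incoming ligand → leaving ligand + complex with two exchanged (k = 0.362 L mol⁻¹ s⁻¹)
    starting complex + incoming ligand → leaving ligand + complex with one exchanged (k = 0.436 L mol⁻¹ s⁻¹)
    2 starting complex → homo dimer (k = 0.0109 L mol⁻¹ s⁻¹)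
    complex with two exchanged + incoming ligand → leaving ligand + complex with three exchanged (k = 0.164 L mol⁻¹ s⁻¹)

Elm, at fill 0.500, stands below our even-spread figure by a factor of 5.43, and cedar, at fill 0.125, by 5.49; the last exchange has the constant 0.0150 L mol⁻¹ s⁻¹, against 0.164 L mol⁻¹ s⁻¹ for the one before it. In cedar, part of the 0.00356 mM comes from the path to homo dimer acting together with the gradual adding of incoming ligand: without that path cedar gives 0.00220 mM, and with the charge added at once 0.00249 mM.

All runs are simulated with made-up constants, noise included.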